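**Plan**

Ring A is numbered C1 (bears the methylidene carbon Cm), C2 (4-hydroxyphenyl), C3/C4 (CH), C5 (CH2OH), C6 (arylethynyl).
Cuts: Cm=C of the quinone methide back to Cm–H (oxidation last); C2–aryl and C6–alkynyl back to aryl triflates, which exposes two oxygens meta to each other with the hindered C1 between them; then ring A itself at C6–C1, C2–C3 and C5–C6.
This leaves a vinylketene (C3–C4–C5–C6 plus the CH2O carbon, from diazo ketone 5) and a silyloxyalkyne (C1–C2 with Cm and both of its aryl rings, 15).
Forward: 5 (2 steps) and 15 (3 steps) are joined in a benzannulation that makes ring A, the only ring built, as C6–OH/C2–OTIPS; the C6 oxygen becomes the alkyne (triflate, Sonogashira), the C2 oxygen the aryl group (desilylation, triflate, Suzuki); acid removes all protecting groups and DDQ sets the quinone methide.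
Stereochemistry: the target has no stereocentre and no configurational double bond, so nothing has to be controlled; the E-alkene of 5 disappears on aromatisation.

Key step: step 6

Assumption: the SMILES carries no stereodescriptor; any twist of the crowded triaryl array is taken as not configurationally fixed, because the phenol and quinone methide rings on Cm exchange by tautomerism, so no asymmetric step is planned.

**Route**

Step 1
Reactants: 1 (tert-butyldimethylsilyloxy)acetaldehyde; 2 1-(triphenylphosphoranylidene)propan-2-one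
Product: 3 (E)-5-[(tert-butyldimethylsilyl)oxy]pent-3-en-2-one
Conditions: CH2Cl2, rt
Reagents that add atoms: none
Why: Wittig olefination with a stabilised acyl ylide should give the (E)-enone selectively and leaves the silyl ether untouched.

Step 2
Reactants: 3 (E)-5-[(tert-butyldimethylsilyl)oxy]pent-3-en-2-one
Product: 5 (E)-5-[(tert-butyldimethylsilyl)oxy]-1-diazopent-3-en-2-one, via trifluoroacetyl diketone 4 (not isolated)
Conditions: LiHMDS, THF, −78 °C; CF3CO2CH2CF3, −78 °C; cold 5% aq HCl work-up; then MsN3, Et3N, H2O (1 equiv), MeCN, rt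
Reagents that add atoms: methanesulfonyl azide, CS(=O)(=O)N=[N+]=[N-] (the diazo nitrogens); 2,2,2-trifluoroethyl trifluoroacetate, O=C(OCC(F)(F)F)C(F)(F)F (trifluoroacetyl group, present only in 4)
Why: Kinetic α′-deprotonation, Claisen-type trifluoroacetylation and detrifluoroacetylative (Regitz-type) diazo transfer install the diazo group without exposing the conjugated alkene to diazomethane, which would add to it as a 1,3-dipole if the acid chloride route were used.

Step 3
Reactants: 6 1-bromo-4-(methoxymethoxy)benzene; 7 4-(methoxymethoxy)benzaldehyde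
Product: 9 bis[4-(methoxymethoxy)phenyl]methanol, via aryl Grignard reagent 8 (not isolated)
Conditions: Mg, THF, rt to 40 °C; then 7, 0 °C to rt; sat. aq NH4Cl
Reagents that add atoms: magnesium, [Mg] (kept only in 8)
Why: Grignard addition of an arylmagnesium bromide to an aromatic aldehyde should give the benzhydrol, and aryl MOM ethers tolerate organomagnesium reagents.

Step 4
Reactants: 9 bis[4-(methoxymethoxy)phenyl]methanol; 10 ethynylmagnesium bromide
Product: 12 3,3-bis[4-(methoxymethoxy)phenyl]prop-1-yne, via benzhydryl chloride 11 (not isolated)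
Conditions: PPh3, CCl4, CH2Cl2, 0 °C to rt; evaporate; then added to 10 (4 equiv), THF, 0 °C to rt
Reagents that add atoms: carbon tetrachloride, ClC(Cl)(Cl)Cl (its chlorine only in 11)
Why: Appel chlorination makes the doubly alkoxyaryl-stabilised benzhydryl chloride without acid or nucleophilic base (the MOM ethers stay on), and this SN1-active halide should be alkynylated at carbon by the excess alkynyl Grignard reagent, the excess suppressing double alkylation.

Step 5
Reactants: 12 3,3-bis[4-(methoxymethoxy)phenyl]prop-1-yne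
Product: 15 3,3-bis[4-(methoxymethoxy)phenyl]-1-[(triisopropylsilyl)oxy]prop-1-yne, via lithium acetylide 13 (not isolated), via lithium ynolate 14 (not isolated)
Conditions: n-BuLi (1.0 equiv), THF, −78 °C; then t-BuOOLi (from t-BuOOH and LiHMDS, THF, −78 °C), −78 to 0 °C; TIPSOTf, −78 to 0 °C
Reagents that add atoms: tert-butyl hydroperoxide, CC(C)(C)OO (one oxygen); triisopropylsilyl trifluoromethanesulfonate, CC(C)[Si](OS(=O)(=O)C(F)(F)F)(C(C)C)C(C)C (the silyl group); n-butyllithium, [Li]CCCC (lithium only in 13 and 14)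
Why: Oxidation of a lithium acetylide with lithium tert-butyl peroxide (electrophilic oxygen transfer to a carbanion) should give the lithium ynolate, which the bulky silyl triflate traps on oxygen, while one equivalent of n-BuLi at −78 °C removes only the sp C–H and leaves the doubly benzylic C–H in place.

Step 6
Reactants: 5 (E)-5-[(tert-butyldimethylsilyl)oxy]-1-diazopent-3-en-2-one (1.5 equiv); 15 3,3-bis[4-(methoxymethoxy)phenyl]-1-[(triisopropylsilyl)oxy]prop-1-yne
Product: 20 2-{bis[4-(methoxymethoxy)phenyl]methyl}-6-{[(tert-butyldimethylsilyl)oxy]methyl}-3-[(triisopropylsilyl)oxy]phenol, via vinylketene 16 (not isolated), via vinylcyclobutenone 17 (not isolated), via dienylketene 18 (not isolated), via cyclohexadienone 19 (not isolated)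
Conditions: hν (medium-pressure Hg lamp, Pyrex filter), ClCH2CH2Cl, rt; then 80 °C
Reagents that add atoms: none
Why: Light induces Wolff rearrangement of 5 (loss of N2, vinyl shift) to vinylketene 16, which adds across the electron-rich triple bond of 15 in a [2+2] cycloaddition to give 4-vinylcyclobutenone 17, whose strain drives 4π electrocyclic opening (light or 80 °C) to dienylketene 18, 6π electrocyclisation to dienone 19 and tautomerisation to phenol 20. The closest known reaction type is the Danheiser benzannulation in its diazo ketone (photo-Wolff) variant with trialkylsilyloxyalkynes. Ring A, the only ring formed, is closed by the 6π electrocyclisation (C5–C6) after C6–C1 and C2–C3 were made in the [2+2] step. No stereocentre results, because the sp3 carbons of 17 and 19 become aromatic. The step needs one regiochemistry of ketene–alkyne union, and the polarity of the ynol ether secures it: its nucleophilic β-carbon (carrying the diarylmethyl group) bonds to the ketene carbonyl carbon, so the free OH ends at C6 between C1 and C5 and the OTIPS group at C2. Filtering the light through Pyrex keeps the aryl ether chromophores unexcited, and the hindered phenol formed is a poor trap for surplus ketene.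

Step 7
Reactants: 20 2-{bis[4-(methoxymethoxy)phenyl]methyl}-6-{[(tert-butyldimethylsilyl)oxy]methyl}-3-[(triisopropylsilyl)oxy]phenol
Product: 21 2-{bis[4-(methoxymethoxy)phenyl]methyl}-6-{[(tert-butyldimethylsilyl)oxy]methyl}-3-[(triisopropylsilyl)oxy]phenyl trifluoromethanesulfonate
Conditions: Tf2O, pyridine, CH2Cl2, −78 to 0 °C
Reagents that add atoms: trifluoromethanesulfonic anhydride, O=S(=O)(OS(=O)(=O)C(F)(F)F)C(F)(F)F
Why: O-Sulfonylation with Tf2O/pyridine (N-triflylpyridinium) is small and reactive enough for the di-ortho-substituted phenol, and the buffered medium leaves silyl and MOM ethers intact.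

Step 8
Reactants: 7 4-(methoxymethoxy)benzaldehyde
Product: 22 1-ethynyl-4-(methoxymethoxy)benzene
Conditions: dimethyl (1-diazo-2-oxopropyl)phosphonate, K2CO3, MeOH, rt
Reagents that add atoms: dimethyl (1-diazo-2-oxopropyl)phosphonate, COP(=O)(OC)C(=[N+]=[N-])C(C)=O (the terminal alkyne carbon)
Why: Seyferth–Gilbert homologation in the Bestmann–Ohira modification should convert the aromatic aldehyde into the terminal alkyne under mild basic conditions that the MOM ether tolerates.

Step 9
Reactants: 21 aryl triflate (C6–OTf); 22 1-ethynyl-4-(methoxymethoxy)benzene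
Product: 23 tert-butyl{[3-{bis[4-(methoxymethoxy)phenyl]methyl}-2-{[4-(methoxymethoxy)phenyl]ethynyl}-4-[(triisopropylsilyl)oxy]benzyl]oxy}dimethylsilane
Conditions: PdCl2(PPh3)2 (cat.), CuI (cat.), n-Bu4NI, Et3N/DMF, 70 °C, slow addition of 22
Reagents that add atoms: none
Why: Sonogashira coupling of an aryl triflate with a terminal alkyne should form the C6–C(sp) bond, with iodide to stabilise the arylpalladium intermediate, slow alkyne addition to limit homocoupling, and an amine base that avoids carbonate-assisted C–H arylation of the neighbouring diarylmethyl rings.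

Step 10
Reactants: 23 silyl-protected diarylalkyne
Product: 24 2-{bis[4-(methoxymethoxy)phenyl]methyl}-4-{[(tert-butyldimethylsilyl)oxy]methyl}-3-{[4-(methoxymethoxy)phenyl]ethynyl}phenol
Conditions: TBAF (1.0 equiv), THF, −20 to 0 °C; sat. aq NH4Cl
Reagents that add atoms: none
Why: In fluoride-mediated desilylation an aryl silyl ether (phenoxide leaving group) is cleaved much faster than a primary alkyl TBS ether, so one equivalent of TBAF at low temperature should unmask only the C2 oxygen.

Step 11
Reactants: 24 C2 phenol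
Product: 25 2-{bis[4-(methoxymethoxy)phenyl]methyl}-4-{[(tert-butyldimethylsilyl)oxy]methyl}-3-{[4-(methoxymethoxy)phenyl]ethynyl}phenyl trifluoromethanesulfonate
Conditions: Tf2O, pyridine, CH2Cl2, −78 to 0 °C
Reagents that add atoms: trifluoromethanesulfonic anhydride, O=S(=O)(OS(=O)(=O)C(F)(F)F)C(F)(F)F
Why: Phenol O-triflation with Tf2O/pyridine is fast at the mono-ortho-substituted OH, and the alkyne, TBS ether and MOM ethers are inert under the buffered conditions.

Step 12
Reactants: 25 aryl triflate (C2–OTf); 26 [4-(methoxymethoxy)phenyl]boronic acid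
Product: 27 2-{bis[4-(methoxymethoxy)phenyl]methyl}-4-{[(tert-butyldimethylsilyl)oxy]methyl}-4'-(methoxymethoxy)-3-{[4-(methoxymethoxy)phenyl]ethynyl}-1,1'-biphenyl
Conditions: Pd(OAc)2, SPhos (cat.), K3PO4, toluene/H2O, 80 °C
Reagents that add atoms: none
Why: Suzuki–Miyaura coupling with a dialkylbiarylphosphine ligand should couple the ortho-hindered triflate at 80 °C, where transmetalation with the boronic acid outpaces cyclopalladation towards a fluorene.

Step 13
Reactants: 27 fully protected triarylmethane
Product: 28 4,4'-{[3-(hydroxymethyl)-6-(4-hydroxyphenyl)-2-[(4-hydroxyphenyl)ethynyl]phenyl]methylene}diphenol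
Conditions: conc. HCl, MeOH/THF, 45 °C
Reagents that add atoms: none
Why: Acid-catalysed acetal exchange should remove the four aryl MOM ethers and solvolyse the primary TBS ether in one operation, under conditions that the diarylalkyne, the triarylmethane C–H and the benzylic alcohol survive.

Step 14
Reactants: 28 leuco pentaol
Product: 29 selaginellin
Conditions: DDQ (1.0 equiv), 1,4-dioxane, rt
Reagents that add atoms: none
Why: DDQ dehydrogenation of a 4-hydroxyphenyl-substituted triarylmethane (leuco form) to the quinone methide, a fuchsone-type oxidation, removes the only para-hydroxybenzylic hydrogen in the molecule, and one equivalent should avoid further phenol oxidation.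

**Compound list**

1 | (tert-butyldimethylsilyloxy)acetaldehyde | CC(C)(C)[Si](C)(C)OCC=O | starting material
2 | 1-(triphenylphosphoranylidene)propan-2-one | CC(=O)C=P(c1ccccc1)(c1ccccc1)c1ccccc1 | starting material
3 | (E)-5-[(tert-butyldimethylsilyl)oxy]pent-3-en-2-one | CC(=O)/C=C/CO[Si](C)(C)C(C)(C)C | intermediate
4 | (E)-7-[(tert-butyldimethylsilyl)oxy]-1,1,1-trifluorohept-5-ene-2,4-dione (formed in situ, as its lithium enolate) | CC(C)(C)[Si](C)(C)OC/C=C/C(=O)CC(=O)C(F)(F)F | intermediate
5 | (E)-5-[(tert-butyldimethylsilyl)oxy]-1-diazopent-3-en-2-one | CC(C)(C)[Si](C)(C)OC/C=C/C(=O)C=[N+]=[N-] | intermediate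
6 | 1-bromo-4-(methoxymethoxy)benzene | COCOc1ccc(Br)cc1 | starting material
7 | 4-(methoxymethoxy)benzaldehyde | COCOc1ccc(C=O)cc1 | starting material
8 | [4-(methoxymethoxy)phenyl]magnesium bromide (formed in situ) | COCOc1ccc([Mg]Br)cc1 | intermediate
9 | bis[4-(methoxymethoxy)phenyl]methanol | COCOc1ccc(cc1)C(O)c1ccc(OCOC)cc1 | intermediate
10 | ethynylmagnesium bromide | C#C[Mg]Br | starting material
11 | chlorobis[4-(methoxymethoxy)phenyl]methane (formed in situ) | COCOc1ccc(cc1)C(Cl)c1ccc(OCOC)cc1 | intermediate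
12 | 3,3-bis[4-(methoxymethoxy)phenyl]prop-1-yne | COCOc1ccc(cc1)C(C#C)c1ccc(OCOC)cc1 | intermediate
13 | lithium 3,3-bis[4-(methoxymethoxy)phenyl]prop-1-yn-1-ide (formed in situ) | COCOc1ccc(cc1)C(C#C[Li])c1ccc(OCOC)cc1 | intermediate
14 | lithium 3,3-bis[4-(methoxymethoxy)phenyl]prop-1-yn-1-olate (formed in situ) | COCOc1ccc(cc1)C(C#CO[Li])c1ccc(OCOC)cc1 | intermediate
15 | 3,3-bis[4-(methoxymethoxy)phenyl]-1-[(triisopropylsilyl)oxy]prop-1-yne | COCOc1ccc(cc1)C(C#CO[Si](C(C)C)(C(C)C)C(C)C)c1ccc(OCOC)cc1 | intermediate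
16 | (E)-5-[(tert-butyldimethylsilyl)oxy]penta-1,3-dien-1-one (vinylketene, formed in situ) | O=C=C/C=C/CO[Si](C)(C)C(C)(C)C | intermediate
17 | 2-{bis[4-(methoxymethoxy)phenyl]methyl}-4-[(E)-3-[(tert-butyldimethylsilyl)oxy]prop-1-en-1-yl]-3-[(triisopropylsilyl)oxy]cyclobut-2-en-1-one (racemic, formed in situ) | O=C1C(C(c2ccc(OCOC)cc2)c2ccc(OCOC)cc2)=C(O[Si](C(C)C)(C(C)C)C(C)C)C1/C=C/CO[Si](C)(C)C(C)(C)C | intermediate
18 | (3E,5E)-2-{bis[4-(methoxymethoxy)phenyl]methyl}-7-[(tert-butyldimethylsilyl)oxy]-3-[(triisopropylsilyl)oxy]hepta-1,3,5-trien-1-one (dienylketene, formed in situ) | O=C=C(C(c1ccc(OCOC)cc1)c1ccc(OCOC)cc1)/C(O[Si](C(C)C)(C(C)C)C(C)C)=C\C=C\CO[Si](C)(C)C(C)(C)C | intermediate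
19 | 2-{bis[4-(methoxymethoxy)phenyl]methyl}-6-{[(tert-butyldimethylsilyl)oxy]methyl}-3-[(triisopropylsilyl)oxy]cyclohexa-2,4-dien-1-one (racemic, formed in situ) | O=C1C(C(c2ccc(OCOC)cc2)c2ccc(OCOC)cc2)=C(O[Si](C(C)C)(C(C)C)C(C)C)C=CC1CO[Si](C)(C)C(C)(C)C | intermediate
20 | 2-{bis[4-(methoxymethoxy)phenyl]methyl}-6-{[(tert-butyldimethylsilyl)oxy]methyl}-3-[(triisopropylsilyl)oxy]phenol | Oc1c(CO[Si](C)(C)C(C)(C)C)ccc(O[Si](C(C)C)(C(C)C)C(C)C)c1C(c1ccc(OCOC)cc1)c1ccc(OCOC)cc1 | intermediate
21 | 2-{bis[4-(methoxymethoxy)phenyl]methyl}-6-{[(tert-butyldimethylsilyl)oxy]methyl}-3-[(triisopropylsilyl)oxy]phenyl trifluoromethanesulfonate | O=S(=O)(Oc1c(CO[Si](C)(C)C(C)(C)C)ccc(O[Si](C(C)C)(C(C)C)C(C)C)c1C(c1ccc(OCOC)cc1)c1ccc(OCOC)cc1)C(F)(F)F | intermediate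
22 | 1-ethynyl-4-(methoxymethoxy)benzene | C#Cc1ccc(OCOC)cc1 | intermediate
23 | tert-butyl{[3-{bis[4-(methoxymethoxy)phenyl]methyl}-2-{[4-(methoxymethoxy)phenyl]ethynyl}-4-[(triisopropylsilyl)oxy]benzyl]oxy}dimethylsilane | COCOc1ccc(cc1)C#Cc1c(CO[Si](C)(C)C(C)(C)C)ccc(O[Si](C(C)C)(C(C)C)C(C)C)c1C(c1ccc(OCOC)cc1)c1ccc(OCOC)cc1 | intermediate
24 | 2-{bis[4-(methoxymethoxy)phenyl]methyl}-4-{[(tert-butyldimethylsilyl)oxy]methyl}-3-{[4-(methoxymethoxy)phenyl]ethynyl}phenol | COCOc1ccc(cc1)C#Cc1c(CO[Si](C)(C)C(C)(C)C)ccc(O)c1C(c1ccc(OCOC)cc1)c1ccc(OCOC)cc1 | intermediate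
25 | 2-{bis[4-(methoxymethoxy)phenyl]methyl}-4-{[(tert-butyldimethylsilyl)oxy]methyl}-3-{[4-(methoxymethoxy)phenyl]ethynyl}phenyl trifluoromethanesulfonate | COCOc1ccc(cc1)C#Cc1c(CO[Si](C)(C)C(C)(C)C)ccc(OS(=O)(=O)C(F)(F)F)c1C(c1ccc(OCOC)cc1)c1ccc(OCOC)cc1 | intermediate
26 | [4-(methoxymethoxy)phenyl]boronic acid | COCOc1ccc(cc1)B(O)O | starting material
27 | 2-{bis[4-(methoxymethoxy)phenyl]methyl}-4-{[(tert-butyldimethylsilyl)oxy]methyl}-4'-(methoxymethoxy)-3-{[4-(methoxymethoxy)phenyl]ethynyl}-1,1'-biphenyl | COCOc1ccc(cc1)C#Cc1c(CO[Si](C)(C)C(C)(C)C)ccc(-c2ccc(OCOC)cc2)c1C(c1ccc(OCOC)cc1)c1ccc(OCOC)cc1 | intermediate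
28 | 4,4'-{[3-(hydroxymethyl)-6-(4-hydroxyphenyl)-2-[(4-hydroxyphenyl)ethynyl]phenyl]methylene}diphenol | OCc1ccc(-c2ccc(O)cc2)c(C(c2ccc(O)cc2)c2ccc(O)cc2)c1C#Cc1ccc(O)cc1 | intermediate
29 | selaginellin, 4-{[3-(hydroxymethyl)-6-(4-hydroxyphenyl)-2-[(4-hydroxyphenyl)ethynyl]phenyl](4-hydroxyphenyl)methylidene}cyclohexa-2,5-dien-1-one | O=C1C=CC(=C(c2ccc(O)cc2)c2c(-c3ccc(O)cc3)ccc(CO)c2C#Cc2ccc(O)cc2)C=C1 | target

**Count**

Total steps: 14. Longest linear sequence: 11 steps (steps 3, 4, 5, 6, 7, 9, 10, 11, 12, 13, 14, from 6/7 to 29).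

**Steps most likely to fail**

Step 6. The photochemical channel may be starved: light may be absorbed or quenched by the other chromophores, or the excited diazo enone may follow paths other than Wolff rearrangement, so that too little vinylketene reaches the hindered alkyne terminus. The fallback sets out from silyloxyalkyne 15 and comes back at phenol 20, generating the same vinylketene 16 thermally in the dark. Doebner condensation of commercial 3-[(tert-butyldimethylsilyl)oxy]propanal with malonic acid (pyridine, piperidine) should give (E)-5-[(tert-butyldimethylsilyl)oxy]pent-2-enoic acid F1. Ghosez's reagent (1-chloro-N,N,2-trimethylprop-1-en-1-amine, CH2Cl2) should convert it under neutral conditions into (E)-5-[(tert-butyldimethylsilyl)oxy]pent-2-enoyl chloride F2. Slow addition of Et3N to F2 and 15 in toluene should effect 1,4-dehydrochlorination to 16, which 15 captures as cyclobutenone 17; heating at 80 °C then carries 17 through 18 and 19 to 20.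

Step 9. Oxidative addition and transmetalation at the di-ortho-substituted triflate may be slower than copper-mediated dimerisation of the alkyne and S–O cleavage of the triflate. The fallback sets out from triflate 21 and alkyne 22 and comes back at 23, replacing the copper acetylide by a preformed alkynyl metal under base-free conditions. Heating 22 with tributyltin methoxide (methanol distilled off) should give tributyl{[4-(methoxymethoxy)phenyl]ethynyl}stannane F3. Stille coupling of F3 with 21 (Pd(PPh3)4, LiCl, 1,4-dioxane, 100 °C) should then deliver 23.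

Step 5. Proton transfer from the doubly benzylic propargylic position during the slow oxygen transfer at 0 °C (acetylide to propargyl/allenyl anion) would divert the acetylide before it is oxygenated. The fallback sets out from aryl bromide 6 and comes back at silyloxyalkyne 15, reaching ynolate 14 by ester homologation instead. Commercial methyl (4-hydroxyphenyl)acetate is protected (MOMCl, i-Pr2NEt, CH2Cl2) as methyl [4-(methoxymethoxy)phenyl]acetate F4. Palladium-catalysed α-arylation of F4 with 6 (Pd(dba)2, P(t-Bu)3, LiHMDS, toluene) should give methyl bis[4-(methoxymethoxy)phenyl]acetate F5. Kowalski ester homologation follows: F5 is added to preformed LiCHBr2 (CH2Br2, LiTMP, THF, −78 °C), then LiHMDS gives the enolate of 1,1-dibromo-3,3-bis[4-(methoxymethoxy)phenyl]propan-2-one F6, and n-BuLi (−78 to 0 °C) triggers bromine–lithium exchange and 1,2-shift of the diarylmethyl group to ynolate 14. Silylation with TIPSOTf as in step 5 gives 15.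

**Further compounds**

F1 | step 6 | (E)-5-[(tert-butyldimethylsilyl)oxy]pent-2-enoic acid | CC(C)(C)[Si](C)(C)OCC/C=C/C(O)=O
F2 | step 6 | (E)-5-[(tert-butyldimethylsilyl)oxy]pent-2-enoyl chloride | CC(C)(C)[Si](C)(C)OCC/C=C/C(Cl)=O
F3 | step 9 | tributyl{[4-(methoxymethoxy)phenyl]ethynyl}stannane | CCCC[Sn](CCCC)(CCCC)C#Cc1ccc(OCOC)cc1
F4 | step 5 | methyl [4-(methoxymethoxy)phenyl]acetate | COCOc1ccc(CC(=O)OC)cc1
F5 | step 5 | methyl bis[4-(methoxymethoxy)phenyl]acetate | COCOc1ccc(cc1)C(C(=O)OC)c1ccc(OCOC)cc1
F6 | step 5 | 1,1-dibromo-3,3-bis[4-(methoxymethoxy)phenyl]propan-2-one | COCOc1ccc(cc1)C(C(=O)C(Br)Br)c1ccc(OCOC)cc1
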